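Ring C is disconnected across C2–C3 and C4–C4a, so the C3–C4 unit is excised as a two-carbon ketene equivalent. The key step is a catalytic enantioselective oxa-Povarov-type [4+2] annulation: an O-aryl oxocarbenium ion (C4a=C8a–O1+=C2, a cationic 2-oxadiene) adds ethoxyacetylene at C2 and the ketenium carbon is captured by C4a, the one unsubstituted, doubly oxygen-flanked carbon of the hexasubstituted ring A; this sets C2 and both C–C bonds at once. The precursor is an O-aryl O-pivaloyl acetal of protected 3,4-dihydroxybenzaldehyde with a 2,4-diallylphloroglucinol ether; the allyl groups become prenyl groups by late cross-metathesis.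

Key step: step 8

Assumption: flavanone numbering is used (O1, C2–C4, C4a, C5–C8, C8a) and C2 is S. Whichever antipode of the chiral acid delivers 2S is taken, the sense being checked in a first run.

Step 1
Reactants: 1 phloroglucinol
Product: 2 3,5-bis(methoxymethoxy)phenol
Conditions: MOMCl (2.0 equiv), i-Pr2NEt, DMF, 0 °C to rt; chromatographic separation
Reagents that add atoms: chloromethyl methyl ether (MOMCl), COCCl
Why: Williamson-type O-alkylation (MOM ether formation) of the threefold-symmetric triol is statistical but gives a single bis-ether, which is separated from the mono- and tris-ethers.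

Step 2
Reactants: 2 3,5-bis(methoxymethoxy)phenol
Product: 3 [3,5-bis(methoxymethoxy)phenoxy]triisopropylsilane
Conditions: TIPSCl, imidazole, DMF, rt
Reagents that add atoms: triisopropylsilyl chloride (TIPSCl), CC(C)[Si](Cl)(C(C)C)C(C)C
Why: Silylation marks the future O1 with a bulky TIPS group that does not direct lithiation, survives n-BuLi and is cleaved orthogonally to MOM.

Step 3
Reactants: 3 [3,5-bis(methoxymethoxy)phenoxy]triisopropylsilane
Product: 4 [4-allyl-3,5-bis(methoxymethoxy)phenoxy]triisopropylsilane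
Conditions: n-BuLi, THF, 0 °C; then CuBr·SMe2 (10 mol%), allyl bromide, −40 °C to rt
Reagents that add atoms: allyl bromide, C=CCBr
Why: Directed ortho-metalation lithiates the carbon flanked by both MOM ethers (cooperative chelation; the para TIPS ether cannot undergo silyl migration), and the aryl copper species formed by transmetalation is allylated.

Step 4
Reactants: 4 [4-allyl-3,5-bis(methoxymethoxy)phenoxy]triisopropylsilane
Product: 5 2-allyl-5-(allyloxy)-1,3-bis(methoxymethoxy)benzene
Conditions: CsF, allyl bromide, DMF, rt to 50 °C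
Reagents that add atoms: allyl bromide, C=CCBr
Why: Fluoride cleaves the aryl silyl ether and the caesium phenoxide is O-allylated in the same flask (desilylation followed by Williamson etherification).

Step 5
Reactants: 5 2-allyl-5-(allyloxy)-1,3-bis(methoxymethoxy)benzene
Product: 6 2,4-diallyl-3,5-bis(methoxymethoxy)phenol
Conditions: PhNEt2, 190 °C
Reagents that add atoms: none
Why: The aromatic Claisen rearrangement ([3,3]-sigmatropic) moves the allyl group to one of the two equivalent ortho carbons (the para carbon is blocked) and frees the phenol that becomes O1, leaving one ring C–H (the future C4a).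

Step 6
Reactants: 7 3,4-dihydroxybenzaldehyde
Product: 8 3,4-bis(tert-butyldimethylsilyloxy)benzaldehyde
Conditions: TBSCl, imidazole, DMF, rt
Reagents that add atoms: tert-butyldimethylsilyl chloride (TBSCl), CC(C)(C)[Si](C)(C)Cl
Why: Standard silylation protects both catechol hydroxyls as silyl ethers, which, unlike acetals, tolerate the acyl chloride and Lewis acid of step 7.

Step 7
Reactants: 8 3,4-bis(tert-butyldimethylsilyloxy)benzaldehyde; 6 2,4-diallyl-3,5-bis(methoxymethoxy)phenol
Product: 10 [2,4-diallyl-3,5-bis(methoxymethoxy)phenoxy][3,4-bis(tert-butyldimethylsilyloxy)phenyl]methyl pivalate (racemic), via chloro pivalate 9 (not isolated)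
Conditions: 8, PivCl, ZnCl2 (2 mol%), CH2Cl2, 0 °C to rt; then 6, NaH, THF–DMF, −30 to 0 °C
Reagents that add atoms: pivaloyl chloride (PivCl), CC(C)(C)C(=O)Cl
Why: ZnCl2-catalysed addition of the acyl chloride across the aldehyde C=O gives the α-chloroalkyl ester, whose chloride is displaced by the phenoxide oxygen (acyloxyalkylation of a phenol, as in pivaloyloxymethyl ether formation), the hindered pivalate resisting acyl transfer; the acetal carbon is racemic and is planarised in step 8.

Step 8
Reactants: 10 [2,4-diallyl-3,5-bis(methoxymethoxy)phenoxy][3,4-bis(tert-butyldimethylsilyloxy)phenyl]methyl pivalate; 11 ethoxyacetylene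
Product: 14 (2S)-6,8-diallyl-2-[3,4-bis(tert-butyldimethylsilyloxy)phenyl]-5,7-bis(methoxymethoxy)chroman-4-one, via oxocarbenium ion 12 (not isolated), via 4-ethoxy-2H-chromene 13 (not isolated)
Conditions: IDPi acid HN[P(=NTf)(O2Ar*)]2 (imidodiphosphorimidate; Ar* = 3,3'-bis[3,5-bis(trifluoromethyl)phenyl]-1,1'-binaphthalene-2,2'-diyl; 5 mol%; enantiomer chosen for the 2S product), 11 (3 equiv), toluene, −60 °C; then oxalic acid, THF–H2O, 0 °C
Reagents that add atoms: water, O
Why: Proposed new method: the chiral acid protonates the pivalate carbonyl of 10 and pivalic acid (a far better nucleofuge than the aryloxide) leaves, giving the O-aryl oxocarbenium ion 12 as a contact ion pair with the imidodiphosphorimidate anion; this cationic 2-oxadiene (C4a=C8a–O1+=C2) is attacked at C2 by the nucleophilic CH terminus of 11 (bond C2–C3) and the resulting ketene oxonium (α-ethoxyvinyl) cation is captured at once by C4a (bond C4–C4a), loss of the ring proton returning the acid. The closest known reaction types are the SnCl4-promoted oxa-Povarov annulation of O-aryl oxocarbenium ions with alkenes, keteniminium Friedel–Crafts cyclisations and counteranion-directed additions to aldehyde-derived oxocarbenium ions by acids of this class; the ynol ether partner and enantiocontrol on an O-aryl oxocarbenium ion are the new elements. Ring C closes by a six-membered Friedel–Crafts attack on the digonal carbon of the ketene oxonium ion (6-exo-dig with respect to its C4=O+ bond, the C3=C4 bond staying in the ring), so the whole is a stepwise polar [4+2] annulation. C2, the only new stereocentre, is set in the first C–C bond formation by the chiral anion, which covers one face of the planar ion pair inside its binaphthyl pocket. The step needs regiocontrol of the arene attack, secured because C4a is the only unsubstituted carbon of ring A and lies ortho/para to three oxygens, and chemoselectivity for the ynol ether, secured by carrying terminal allyl groups, which are poor π-nucleophiles and, unlike an ortho prenyl group, cannot close a Prins ring onto C2; the MOM acetals ionise far more slowly than the benzylic acyloxy acetal. Mild aqueous acid then hydrolyses enol ether 13 to ketone 14 without touching C2.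

Step 9
Reactants: 14 (2S)-6,8-diallyl-2-[3,4-bis(tert-butyldimethylsilyloxy)phenyl]-5,7-bis(methoxymethoxy)chroman-4-one
Product: 15 (2S)-2-[3,4-bis(tert-butyldimethylsilyloxy)phenyl]-5,7-bis(methoxymethoxy)-6,8-bis(3-methylbut-2-en-1-yl)chroman-4-one
Conditions: second-generation Grubbs catalyst (5 mol%), 2-methyl-2-butene (excess), CH2Cl2, 40 °C
Reagents that add atoms: 2-methyl-2-butene, CC=C(C)C
Why: Olefin cross-metathesis of both terminal allyl groups with excess 2-methyl-2-butene converts them into prenyl groups under neutral conditions that leave C2 untouched.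

Step 10
Reactants: 15 (2S)-2-[3,4-bis(tert-butyldimethylsilyloxy)phenyl]-5,7-bis(methoxymethoxy)-6,8-bis(3-methylbut-2-en-1-yl)chroman-4-one
Product: 17 6,8-diprenyleriodictyol [(2S)-2-(3,4-dihydroxyphenyl)-5,7-dihydroxy-6,8-bis(3-methylbut-2-en-1-yl)chroman-4-one], via bis-MOM catechol flavanone 16 (not isolated)
Conditions: KHF2, MeOH–THF, rt; then HCl (3 M in MeOH), 45 °C
Reagents that add atoms: none
Why: Fluoride from KHF2 removes the two phenolic TBS ethers and acid-catalysed transacetalisation with methanol then removes the two MOM ethers, both under non-basic conditions that avoid ring opening of the flavanone and so keep the 2S centre.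

Compound list
1 | phloroglucinol (benzene-1,3,5-triol) | Oc1cc(O)cc(O)c1 | starting material
2 | 3,5-bis(methoxymethoxy)phenol | COCOc1cc(O)cc(OCOC)c1 | intermediate
3 | [3,5-bis(methoxymethoxy)phenoxy]triisopropylsilane | COCOc1cc(OCOC)cc(O[Si](C(C)C)(C(C)C)C(C)C)c1 | intermediate
4 | [4-allyl-3,5-bis(methoxymethoxy)phenoxy]triisopropylsilane | C=CCc1c(OCOC)cc(O[Si](C(C)C)(C(C)C)C(C)C)cc1OCOC | intermediate
5 | 2-allyl-5-(allyloxy)-1,3-bis(methoxymethoxy)benzene | C=CCOc1cc(OCOC)c(CC=C)c(OCOC)c1 | intermediate
6 | 2,4-diallyl-3,5-bis(methoxymethoxy)phenol | Oc1cc(OCOC)c(CC=C)c(OCOC)c1CC=C | intermediate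
7 | 3,4-dihydroxybenzaldehyde | O=Cc1ccc(O)c(O)c1 | starting material
8 | 3,4-bis(tert-butyldimethylsilyloxy)benzaldehyde | O=Cc1ccc(O[Si](C)(C)C(C)(C)C)c(O[Si](C)(C)C(C)(C)C)c1 | intermediate
9 | chloro[3,4-bis(tert-butyldimethylsilyloxy)phenyl]methyl pivalate (racemic, not isolated) | CC(C)(C)C(=O)OC(Cl)c1ccc(O[Si](C)(C)C(C)(C)C)c(O[Si](C)(C)C(C)(C)C)c1 | intermediate
10 | [2,4-diallyl-3,5-bis(methoxymethoxy)phenoxy][3,4-bis(tert-butyldimethylsilyloxy)phenyl]methyl pivalate (racemic O-aryl O-acyl acetal) | C=CCc1c(OCOC)cc(OC(OC(=O)C(C)(C)C)c2ccc(O[Si](C)(C)C(C)(C)C)c(O[Si](C)(C)C(C)(C)C)c2)c(CC=C)c1OCOC | intermediate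
11 | ethoxyacetylene (ethyl ethynyl ether) | C#COCC | starting material
12 | O-[2,4-diallyl-3,5-bis(methoxymethoxy)phenyl] oxocarbenium ion of aldehyde 8 (ion pair with the catalyst anion, not isolated) | C=CCc1c(OCOC)cc([O+]=Cc2ccc(O[Si](C)(C)C(C)(C)C)c(O[Si](C)(C)C(C)(C)C)c2)c(CC=C)c1OCOC | intermediate
13 | (2S)-6,8-diallyl-2-[3,4-bis(tert-butyldimethylsilyloxy)phenyl]-4-ethoxy-5,7-bis(methoxymethoxy)-2H-chromene (not isolated) | C=CCc1c(OCOC)c(CC=C)c2c(c1OCOC)C(OCC)=C[C@@H](c1ccc(O[Si](C)(C)C(C)(C)C)c(O[Si](C)(C)C(C)(C)C)c1)O2 | intermediate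
14 | (2S)-6,8-diallyl-2-[3,4-bis(tert-butyldimethylsilyloxy)phenyl]-5,7-bis(methoxymethoxy)chroman-4-one | C=CCc1c(OCOC)c(CC=C)c2c(c1OCOC)C(=O)C[C@@H](c1ccc(O[Si](C)(C)C(C)(C)C)c(O[Si](C)(C)C(C)(C)C)c1)O2 | intermediate
15 | (2S)-2-[3,4-bis(tert-butyldimethylsilyloxy)phenyl]-5,7-bis(methoxymethoxy)-6,8-bis(3-methylbut-2-en-1-yl)chroman-4-one | CC(C)=CCc1c(OCOC)c(CC=C(C)C)c2c(c1OCOC)C(=O)C[C@@H](c1ccc(O[Si](C)(C)C(C)(C)C)c(O[Si](C)(C)C(C)(C)C)c1)O2 | intermediate
16 | (2S)-2-(3,4-dihydroxyphenyl)-5,7-bis(methoxymethoxy)-6,8-bis(3-methylbut-2-en-1-yl)chroman-4-one (not isolated) | CC(C)=CCc1c(OCOC)c(CC=C(C)C)c2c(c1OCOC)C(=O)C[C@@H](c1ccc(O)c(O)c1)O2 | intermediate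
17 | 6,8-diprenyleriodictyol, (2S)-2-(3,4-dihydroxyphenyl)-5,7-dihydroxy-6,8-bis(3-methylbut-2-en-1-yl)chroman-4-one | CC(C)=CCc1c(O)c(CC=C(C)C)c2c(c1O)C(=O)C[C@@H](c1ccc(O)c(O)c1)O2 | target

Total steps: 10. Longest linear sequence: 9 steps (steps 1–5 and 7–10).

Steps most likely to fail

Step 8. Enantiofacial discrimination in the ion pair may be poor. The acid may also protonate the ynol ether faster than it ionises the acetal, which loses the partner and acetylates ring A. The product enol ether may racemise by acid-induced opening of the O1–C2 bond. The fallback uses known chemistry and sets out from 10. A Mukaiyama-type addition of 1,1-bis(trimethylsilyloxy)ethene (Me3SiOTf cat., CH2Cl2, −78 °C, aqueous work-up) should form C2–C3 and give racemic 3-[2,4-diallyl-3,5-bis(methoxymethoxy)phenoxy]-3-[3,4-bis(tert-butyldimethylsilyloxy)phenyl]propanoic acid F1. Trifluoroacetic anhydride (CH2Cl2, 0 °C) should then close ring C by intramolecular Friedel–Crafts acylation at C4a, giving racemic 6,8-diallyl-2-[3,4-bis(tert-butyldimethylsilyloxy)phenyl]-5,7-bis(methoxymethoxy)chroman-4-one F2. Kinetic resolution by asymmetric transfer hydrogenation (RhCl(C5Me5)(TsDPEN), HCO2H/Et3N, the catalyst antipode that reduces the 2R ketone) should convert the unwanted enantiomer into the (2R,4R)-cis-flavan-4-ol F3 and leave the 2S ketone, at the cost of the other enantiomer. The fallback comes back to the route at 14.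

Step 7. The chloro ester may revert to aldehyde and acyl chloride, which would O-pivaloylate the phenoxide, and the ambident phenoxide may be C-alkylated at its free ring carbon. The fallback sets out from 8 and 6. Oxidation of 8 (NaClO2, NaH2PO4, 2-methyl-2-butene, t-BuOH–H2O) should give 3,4-bis(tert-butyldimethylsilyloxy)benzoic acid F4. Esterification with 6 (DCC, DMAP, CH2Cl2) should give 2,4-diallyl-3,5-bis(methoxymethoxy)phenyl 3,4-bis(tert-butyldimethylsilyloxy)benzoate F5. Reductive acetylation of the ester (i-Bu2AlH, CH2Cl2, −78 °C; then Ac2O, pyridine, DMAP) should trap the aluminium hemiacetal as [2,4-diallyl-3,5-bis(methoxymethoxy)phenoxy][3,4-bis(tert-butyldimethylsilyloxy)phenyl]methyl acetate F6. F6 takes the place of 10 under the conditions of step 8, with acetic acid leaving instead of pivalic acid, so the fallback comes back to the route at 14.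

Step 10. During the acidic MOM cleavage a prenyl group may cyclise onto the neighbouring free phenol (chroman formation) or be hydrated. The fallback changes the order of events so that acid never meets a prenyl group, and sets out from 14. Global acidic methanolysis (3 M HCl in MeOH, 60 °C), which allyl groups tolerate, should give (2S)-6,8-diallyl-2-(3,4-dihydroxyphenyl)-5,7-dihydroxychroman-4-one F7. Cross-metathesis of this free tetraphenol with 2-methyl-2-butene (second-generation Grubbs catalyst, CH2Cl2, 40 °C) should then install both prenyl groups, so the fallback comes back to the route at 17.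

Further compounds
F1 | step 8 | racemic 3-[2,4-diallyl-3,5-bis(methoxymethoxy)phenoxy]-3-[3,4-bis(tert-butyldimethylsilyloxy)phenyl]propanoic acid | C=CCc1c(OCOC)cc(OC(CC(=O)O)c2ccc(O[Si](C)(C)C(C)(C)C)c(O[Si](C)(C)C(C)(C)C)c2)c(CC=C)c1OCOC
F2 | step 8 | racemic 6,8-diallyl-2-[3,4-bis(tert-butyldimethylsilyloxy)phenyl]-5,7-bis(methoxymethoxy)chroman-4-one | C=CCc1c(OCOC)c(CC=C)c2c(c1OCOC)C(=O)CC(c1ccc(O[Si](C)(C)C(C)(C)C)c(O[Si](C)(C)C(C)(C)C)c1)O2
F3 | step 8 | (2R,4R)-6,8-diallyl-2-[3,4-bis(tert-butyldimethylsilyloxy)phenyl]-5,7-bis(methoxymethoxy)chroman-4-ol (cis) | C=CCc1c(OCOC)c(CC=C)c2c(c1OCOC)[C@H](O)C[C@H](c1ccc(O[Si](C)(C)C(C)(C)C)c(O[Si](C)(C)C(C)(C)C)c1)O2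
F4 | step 7 | 3,4-bis(tert-butyldimethylsilyloxy)benzoic acid | OC(=O)c1ccc(O[Si](C)(C)C(C)(C)C)c(O[Si](C)(C)C(C)(C)C)c1
F5 | step 7 | 2,4-diallyl-3,5-bis(methoxymethoxy)phenyl 3,4-bis(tert-butyldimethylsilyloxy)benzoate | C=CCc1c(OCOC)cc(OC(=O)c2ccc(O[Si](C)(C)C(C)(C)C)c(O[Si](C)(C)C(C)(C)C)c2)c(CC=C)c1OCOC
F6 | step 7 | [2,4-diallyl-3,5-bis(methoxymethoxy)phenoxy][3,4-bis(tert-butyldimethylsilyloxy)phenyl]methyl acetate (racemic) | C=CCc1c(OCOC)cc(OC(OC(C)=O)c2ccc(O[Si](C)(C)C(C)(C)C)c(O[Si](C)(C)C(C)(C)C)c2)c(CC=C)c1OCOC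
F7 | step 10 | (2S)-6,8-diallyl-2-(3,4-dihydroxyphenyl)-5,7-dihydroxychroman-4-one | C=CCc1c(O)c(CC=C)c2c(c1O)C(=O)C[C@@H](c1ccc(O)c(O)c1)O2
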